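**Strategy.** The five ring carbons C1–C5 are traced back to the five carbons of furfuryl alcohol. Achmatowicz oxidation expands the furan to a six-membered 2H-pyran-3(6H)-one. The key step contracts this O-heterocycle to the carbocycle: amine-induced ring opening and aldol-type 4π closure join pyranone C2 and C6 as the C5–C4 bond and leave the former ring oxygen as the C5 hydroxyl. The vicinal C4–O/C5–O pattern beside the enone thus arises in one operation. The precursor is the 6-silyloxy pyranone. After lipase resolution, the C4 silyloxy group steers a dianion aldol with pentadecanal that sets C5 and C6; acetylation and desilylation finish.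

Key step: step 3

Remark: 2–5 are racemates (5 drawn as one enantiomer of the trans pair), and the C5 descriptor changes from S in 9 and 10 to R in 11 only through a CIP priority switch on desilylation, not through inversion.

Step 1
Reactants: 1 furfuryl alcohol
Product: 2 rac-6-hydroxy-2H-pyran-3(6H)-one
Conditions: mCPBA, CH2Cl2, 0 °C to rt
Reagents that add atoms: mCPBA (3-chloroperoxybenzoic acid), OOC(=O)c1cccc(Cl)c1
Why: Achmatowicz rearrangement: peracid oxidation of the 2-furylcarbinol gives a cis-enedione that closes through the primary hydroxyl to the six-membered hemiacetal, with no stereocentre carried forward.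

Step 2
Reactants: 2 rac-6-hydroxy-2H-pyran-3(6H)-one
Product: 3 rac-6-[(tert-butyldimethylsilyl)oxy]-2H-pyran-3(6H)-one
Conditions: TBSCl, imidazole, CH2Cl2, 0 °C
Reagents that add atoms: TBSCl (tert-butyldimethylsilyl chloride), C[Si](C)(Cl)C(C)(C)C
Why: Silyl ether formation at the hemiacetal hydroxyl gives a non-leaving anomeric group, so that base should later trigger contraction and not loss of the anomeric substituent to an oxidopyrylium species.

Step 3
Reactants: 3 rac-6-[(tert-butyldimethylsilyl)oxy]-2H-pyran-3(6H)-one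
Product: 5 rac-(4S,5R)-4-[(tert-butyldimethylsilyl)oxy]-5-hydroxycyclopent-2-en-1-one, via ring-opened dienolate 4 (not isolated)
Conditions: Et3N (0.2 equiv), DMF, rt
Reagents that add atoms: none
Why: Et3N removes a C2 proton (α to the ketone and to the ring oxygen), the resulting 6H-pyran-3-olate opens by 6π-electrocyclic cleavage of the O1–C6 bond to the acyclic oxido-dienal 4, and the silyloxy-bearing terminus then bonds to the formyl carbon before the alkoxide is protonated. The closest known reaction type is the amine-promoted isomerisation of 6-O-protected Achmatowicz pyranones to 4,5-dioxygenated cyclopent-2-enones, a relative of the Piancatelli 4π closure. The five-membered carbocycle closes by an intramolecular vinylogous aldol addition, formally 5-(enolendo)-exo-trig and best viewed as a conrotatory 4π-electrocyclisation of the oxido-pentadienyl system. C4 and C5 are created together; conrotation with the silyloxy group and the formyl oxygen both outward, backed by base equilibration of the enolisable C5, should give the trans isomer as a racemate, and only the C4 centre is needed later. The step needs deprotonation and ring opening to outrun loss of the anomeric group and β-elimination, which the poor leaving ability of the silyloxy group and the mild base should secure.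

Step 4
Reactants: 5 rac-(4S,5R)-4-[(tert-butyldimethylsilyl)oxy]-5-hydroxycyclopent-2-en-1-one
Product: 6 (4S,5R)-4-[(tert-butyldimethylsilyl)oxy]-5-hydroxycyclopent-2-en-1-one
Conditions: Amano lipase PS, vinyl acetate, MTBE, 30 °C, stopped just past half conversion; chromatography
Reagents that add atoms: none
Why: Enzymatic kinetic resolution by lipase-catalysed irreversible transesterification: with the silyloxy-bearing C4 as the large and the carbonyl carbon as the medium substituent, the empirical size rule for secondary alcohols predicts acylation of the (4R,5S)-enantiomer, so the (4S,5R)-alcohol should remain unreacted.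

Step 5
Reactants: 6 (4S,5R)-4-[(tert-butyldimethylsilyl)oxy]-5-hydroxycyclopent-2-en-1-one; 7 pentadecanal
Product: 9 (4S,5S)-4-[(tert-butyldimethylsilyl)oxy]-5-hydroxy-5-[(1S)-1-hydroxypentadecyl]cyclopent-2-en-1-one, via dilithium enediolate 8 (not isolated)
Conditions: LiN(iPr)2 (2.2 equiv), THF, −78 °C; then 7, −78 °C; AcOH quench at −78 °C
Reagents that add atoms: none
Why: Aldol addition of an α-hydroxy ketone dianion: double deprotonation planarises C5, the aldehyde should add to the enediolate face anti to the C4 silyloxy group (C5 set, side chain trans to O4, hence the cis-4,5-diol), and a Zimmerman–Traxler chair through the O1–Li bridge with the tetradecyl chain equatorial should set (S)-C6.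

Step 6
Reactants: 9 (4S,5S)-4-[(tert-butyldimethylsilyl)oxy]-5-hydroxy-5-[(1S)-1-hydroxypentadecyl]cyclopent-2-en-1-one
Product: 10 (1S)-1-[(1S,5S)-5-[(tert-butyldimethylsilyl)oxy]-1-hydroxy-2-oxocyclopent-3-en-1-yl]pentadecyl acetate
Conditions: Ac2O (1.2 equiv), pyridine, DMAP (cat.), CH2Cl2, 0 °C
Reagents that add atoms: acetic anhydride, CC(=O)OC(C)=O
Why: Chemoselective O-acylation under nucleophilic catalysis: the secondary C6 hydroxyl should react while the tertiary α-ketol hydroxyl at C5 is too hindered, and the product has no α-hydrogen for β-elimination.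

Step 7
Reactants: 10 (1S)-1-[(1S,5S)-5-[(tert-butyldimethylsilyl)oxy]-1-hydroxy-2-oxocyclopent-3-en-1-yl]pentadecyl acetate
Product: 11 (1S)-1-[(1R,5S)-1,5-dihydroxy-2-oxocyclopent-3-en-1-yl]pentadecyl acetate
Conditions: HF·pyridine, THF/pyridine, 0 °C to rt
Reagents that add atoms: none
Why: Fluoride-mediated silyl ether cleavage under buffered, non-basic conditions, chosen to avoid the acetyl migration and retro-aldol cleavage that a basic fluoride source could cause; no stereocentre is touched.

**Compound list**

1 | furfuryl alcohol (furan-2-ylmethanol) | OCc1ccco1 | starting material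
2 | rac-6-hydroxy-2H-pyran-3(6H)-one | O=C1COC(O)C=C1 | intermediate
3 | rac-6-[(tert-butyldimethylsilyl)oxy]-2H-pyran-3(6H)-one | O=C1COC(O[Si](C)(C)C(C)(C)C)C=C1 | intermediate
4 | triethylammonium (2E,4E)-5-[(tert-butyldimethylsilyl)oxy]-1-oxopenta-2,4-dien-2-olate (formyl group cis to C4; ring-opened dienolate) | CC[NH+](CC)CC.O=C/C([O-])=C\C=C\O[Si](C)(C)C(C)(C)C | intermediate
5 | rac-(4S,5R)-4-[(tert-butyldimethylsilyl)oxy]-5-hydroxycyclopent-2-en-1-one (trans, racemate) | O[C@H]1C(=O)C=C[C@@H]1O[Si](C)(C)C(C)(C)C | intermediate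
6 | (4S,5R)-4-[(tert-butyldimethylsilyl)oxy]-5-hydroxycyclopent-2-en-1-one (single enantiomer) | O[C@H]1C(=O)C=C[C@@H]1O[Si](C)(C)C(C)(C)C | intermediate
7 | pentadecanal | CCCCCCCCCCCCCCC=O | starting material
8 | dilithium (5S)-5-[(tert-butyldimethylsilyl)oxy]cyclopenta-1,3-diene-1,2-diolate | [Li]OC1=C(O[Li])[C@@H](O[Si](C)(C)C(C)(C)C)C=C1 | intermediate
9 | (4S,5S)-4-[(tert-butyldimethylsilyl)oxy]-5-hydroxy-5-[(1S)-1-hydroxypentadecyl]cyclopent-2-en-1-one | CCCCCCCCCCCCCC[C@H](O)[C@@]1(O)C(=O)C=C[C@@H]1O[Si](C)(C)C(C)(C)C | intermediate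
10 | (1S)-1-[(1S,5S)-5-[(tert-butyldimethylsilyl)oxy]-1-hydroxy-2-oxocyclopent-3-en-1-yl]pentadecyl acetate | CCCCCCCCCCCCCC[C@H](OC(C)=O)[C@@]1(O)C(=O)C=C[C@@H]1O[Si](C)(C)C(C)(C)C | intermediate
11 | (1S)-1-[(1R,5S)-1,5-dihydroxy-2-oxocyclopent-3-en-1-yl]pentadecyl acetate, i.e. (4S,5R)-5-[(1S)-1-acetoxypentadecyl]-4,5-dihydroxycyclopent-2-en-1-one | CCCCCCCCCCCCCC[C@H](OC(C)=O)[C@@]1(O)C(=O)C=C[C@@H]1O | target

**Total step count:** 7. **Longest linear sequence:** 7 steps (1 to 11).

**Steps most likely to fail**

Risk 1, step 5. The dianion may react through competing open or O5–Li-bound transition states, giving poor control at C6. Deprotonation at the γ-position (C4) instead of C5 would erode the enantiomeric purity. Fallback: from 6, the C5 hydroxyl is silylated (TBSOTf, 2,6-lutidine, CH2Cl2, −78 °C) to (4S,5R)-4,5-bis[(tert-butyldimethylsilyl)oxy]cyclopent-2-en-1-one F1. Soft enolisation with Bu2BOTf and iPr2NEt (CH2Cl2, −78 °C) gives the dibutylboron enolate F2, which should add 7 through a single tight chair transition state, again anti to the C4 silyloxy group, to give (4S,5S)-4,5-bis[(tert-butyldimethylsilyl)oxy]-5-[(1S)-1-hydroxypentadecyl]cyclopent-2-en-1-one F3. Here only the C6 hydroxyl is free, so acetylation (Ac2O, pyridine, DMAP) gives (1S)-1-[(1S,5S)-1,5-bis[(tert-butyldimethylsilyl)oxy]-2-oxocyclopent-3-en-1-yl]pentadecyl acetate F4. HF·pyridine then removes both silyl groups and the sequence comes back to the route at 11.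

Risk 2, step 4. The lipase may discriminate the enantiomers of a hindered α-ketol poorly or acylate it too slowly. Fallback: from 5, esterification with (S)-O-methylmandelic acid (DCC, DMAP cat., CH2Cl2, 0 °C) gives two diastereomeric esters, separable by chromatography or crystallisation: (1R,5S)-5-[(tert-butyldimethylsilyl)oxy]-2-oxocyclopent-3-en-1-yl (2S)-2-methoxy-2-phenylacetate F5 and (1S,5R)-5-[(tert-butyldimethylsilyl)oxy]-2-oxocyclopent-3-en-1-yl (2S)-2-methoxy-2-phenylacetate F6. Methanolysis of F5 (K2CO3 cat., MeOH, 0 °C) comes back to the route at 6.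

Risk 3, step 6. Acylation of the hindered secondary hydroxyl may be sluggish, with competing acetylation of the tertiary C5 hydroxyl or acetyl migration to it. Fallback: from 9, Bu2Sn(OMe)2 (toluene, 60 °C) gives the 5,6-O-dibutylstannylene acetal F7 of diol 9, a 2,2-dibutyl-1,3,2-dioxastannolane spiro-fused at C5 with all configurations unchanged. Its less hindered secondary oxygen should be acylated selectively by acetyl chloride (CH2Cl2, 0 °C), and aqueous work-up comes back to the route at 10.

**Further compounds**

F1 | step 5 | (4S,5R)-4,5-bis[(tert-butyldimethylsilyl)oxy]cyclopent-2-en-1-one | CC(C)(C)[Si](C)(C)O[C@H]1C(=O)C=C[C@@H]1O[Si](C)(C)C(C)(C)C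
F2 | step 5 | dibutylboron enolate of F1, (5S)-2,5-bis[(tert-butyldimethylsilyl)oxy]cyclopenta-1,3-dien-1-yl dibutylborinate | CCCCB(CCCC)OC1=C(O[Si](C)(C)C(C)(C)C)[C@@H](O[Si](C)(C)C(C)(C)C)C=C1
F3 | step 5 | (4S,5S)-4,5-bis[(tert-butyldimethylsilyl)oxy]-5-[(1S)-1-hydroxypentadecyl]cyclopent-2-en-1-one | CCCCCCCCCCCCCC[C@H](O)[C@@]1(O[Si](C)(C)C(C)(C)C)C(=O)C=C[C@@H]1O[Si](C)(C)C(C)(C)C
F4 | step 5 | (1S)-1-[(1S,5S)-1,5-bis[(tert-butyldimethylsilyl)oxy]-2-oxocyclopent-3-en-1-yl]pentadecyl acetate | CCCCCCCCCCCCCC[C@H](OC(C)=O)[C@@]1(O[Si](C)(C)C(C)(C)C)C(=O)C=C[C@@H]1O[Si](C)(C)C(C)(C)C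
F5 | step 4 | (1R,5S)-5-[(tert-butyldimethylsilyl)oxy]-2-oxocyclopent-3-en-1-yl (2S)-2-methoxy-2-phenylacetate | CO[C@H](C(=O)O[C@H]1C(=O)C=C[C@@H]1O[Si](C)(C)C(C)(C)C)c1ccccc1
F6 | step 4 | (1S,5R)-5-[(tert-butyldimethylsilyl)oxy]-2-oxocyclopent-3-en-1-yl (2S)-2-methoxy-2-phenylacetate | CO[C@H](C(=O)O[C@@H]1C(=O)C=C[C@H]1O[Si](C)(C)C(C)(C)C)c1ccccc1
F7 | step 6 | 5,6-O-dibutylstannylene acetal of diol 9 (2,2-dibutyl-1,3,2-dioxastannolane spiro-fused at C5, tetradecyl on the dioxastannolane carbon) | CCCCCCCCCCCCCC[C@@H]1O[Sn](CCCC)(CCCC)O[C@@]12C(=O)C=C[C@@H]2O[Si](C)(C)C(C)(C)C
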